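At early times the teal flask makes more target than isomer of the product: 10% against 2% at 1.50 min. By 4.00 min it holds 25% and 27%.

| flask | substrate | gas | remark | time |
|---|---|---|---|---|
| teal | 1.2 M (fed, over 80 s) | 200 mM (held) | the very flask that is asked about, followed so far; the fed solution adds 0.20 times the starting volume |  |
| blue | 0.80 M (fed, over 80 s) | 200 mM (held) | run made earlier; the fed solution adds 0.20 times the starting volume |  |
| flask | 1.2 M (fed, over 80 s) | 200 mM (held) | the fed solution adds 0.20 times the starting volume | 10 min |

| run | time / min | target / % | isomer of the product / % |
|---|---|---|---|
| teal | 0.333 | 1 | 0 |
| teal | 0.667 | 4 | 0 |
| teal | 1.50 | 10 | 2 |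
| teal | 4.00 | 25 | 27 |
| blue | 2.00 | 13 | 12 |
| blue | 4.00 | 26 | 26 |
| blue | 5.00 | 28 | 31 |
| blue | 8.00 | 38 | 51 |

(each reading ± 2 percentage points)

- charges are per starting volume, the dose included; the dosed solution carries all of it
- at the start none of the gas is in solution
- in a conversion other conformer counts as not yet reacted
- percentages count the whole charge, also what has not yet gone in
- the reaction counts as stopped when no species that holds the substrate changes by six tenths of a point or more over the second half of the time

- which holds at 10 min: what has brought the reaction to rest, or that it has not come to rest (other conformer counts as not reacted) (all of the substrate has reacted / it is still moving / forward and back rates have come level)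
- amount of target at 10 min, in percent of the substrate charged
- amount of isomer of the product at 10 min, in percent of the substrate charged

I take the end state to be target plus isomer filling the charge, so each answer is a share of the product times the product made. Which input must be good? The charge comes first: at 4.00 min the blue run, with 0.80 M against teal's 1.2 M, differs from the teal run by 1 percentage point in target, inside the scatter, so I let blue stand in for teal's later course. Then comes the remainder, what is neither target nor isomer. In the blue run it falls from 48.0% at 4.00 min to 11.0% at 8.00 min, and the same decay gives 5.27% at 10 min. Blue's remainder at 5.00 min is 41.0%, so my reckoning has a fall of 36 points over the second half of the time, and I expect the reaction still moving. Last comes the split. I define it as target over target plus isomer at the latest blue reading, the selectivity, 0.427. Using teal's 0.481 instead would move target by 5.1 points, while doubling the remainder would cost target less, 2.2 points. My reckoning gives 40.4% target and 54.3% isomer.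

The forecast says it is still moving, with 41% target (36% to 46%) and 54% isomer (47% to 61%), since “nothing suggests a plateau”.

At 10 min it is still moving, with 37.0% target and 55.3% isomer.

    substrate + coupling partner → target (k = 0.0300 M⁻¹ s⁻¹)
    gas ⇌ coupling partner, rate k2*(csat - [coupling partner]) (kL = 0.0240 s⁻¹)
    coupling partner + other conformer → isomer of the product (k = 0.0410 M⁻¹ s⁻¹)
    substrate ⇌ other conformer (K = 1.70, k = 0.0130 s⁻¹)

The flask's target stands 1.00 point above the low end of the forecast's range, and the nearest substrate charges at which target has moved by 5 points are 0.219 M and 2.17 M. The flask's own split is 0.401, against the 0.427 read from blue. In the same flask with 0.30 M of substrate, the split 0.427 times that flask's target plus isomer gives 41.5% target, and that flask holds 41.5%.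

The runs are simulated with made-up constants; the scatter is artificial.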